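**Plan** (locants follow the name 2-hydroxy-5-methoxy-3-pentadecyl-1,4-benzoquinone: C1 and C4 carbonyls, C2 OH, C3 pentadecyl, C5 OMe, C6 H)

- Retrosynthesis: first the C1 carbonyl oxygen is removed (para oxidation of a phenol), then the O–Si bond at C2, then the ring bonds C2–C3 and C4–C5. This divides the ring into a C17 ynolate (C3, C4 and the chain) and a four-carbon silylvinylketene (C2, C1, C6, C5 with the methoxy group).
- Enabling feature: the alkyl carbon C3 sits between two oxygen-bearing carbons (C2–OH, C4=O) and C4 is bonded to the methoxy carbon C5. An ynolate that is C-acylated by a ketene and then closed by 6π electrocyclization leaves exactly this 2-alkylresorcinol pattern with an ortho methoxy group.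
- Forward: ethyl hexadecanoate becomes the dibromomethyl ketone, which is rearranged to the ynolate only in the flask of the key step. 4-Methoxybut-3-en-2-one becomes the silylvinylketene by diazo transfer, C-silylation and Wolff rearrangement. One benzannulation joins the halves and makes the only ring; para oxidation and desilylation give the hydroxyquinone.
- Stereochemistry: the target has no stereocentre; the E enol ether of the four-carbon half is erased on aromatization.

Key step: step 5

**Route**

Step 1
Reactants: 1 ethyl hexadecanoate
Product: 2 1,1-dibromoheptadecan-2-one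
Conditions: CH2Br2, lithium 2,2,6,6-tetramethylpiperidide (LiTMP), THF, −90 °C; add 1; AcOH quench at −90 °C
Reagents that add atoms: dibromomethane, BrCBr
Why: First stage of the Kowalski homologation, in which dibromomethyllithium adds once to the ester carbonyl to give a tetrahedral lithium alkoxide that is stable at low temperature (no double addition) and collapses on acidic quench to the dibromomethyl ketone with loss of ethanol.

Step 2
Reactants: 3 (E)-4-methoxybut-3-en-2-one
Product: 5 (E)-1-diazo-4-methoxybut-3-en-2-one, via trifluoroacetyl diketone 4 (not isolated)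
Conditions: LiN(SiMe3)2, THF, −78 °C; CF3CO2CH2CF3; AcOH quench; then MeSO2N3, Et3N, H2O, MeCN, rt
Reagents that add atoms: methanesulfonyl azide, CS(=O)(=O)N=[N+]=[N-]; 2,2,2-trifluoroethyl trifluoroacetate, FC(F)(F)COC(=O)C(F)(F)F (its atoms are held only in 4)
Why: Detrifluoroacetylative diazo transfer, in which the kinetic methyl enolate is trifluoroacetylated to the activated 1,3-diketone 4 and the sulfonyl azide then transfers the diazo group with loss of the trifluoroacetyl group, a sequence suited to enones because no diazomethane can add to the double bond.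

Step 3
Reactants: 5 (E)-1-diazo-4-methoxybut-3-en-2-one
Product: 6 (E)-1-diazo-4-methoxy-1-(triisopropylsilyl)but-3-en-2-one
Conditions: i-Pr3SiOTf, i-Pr2NEt, Et2O–hexane, 0 °C to rt
Reagents that add atoms: triisopropylsilyl triflate, CC(C)[Si](OS(=O)(=O)C(F)(F)F)(C(C)C)C(C)C
Why: C-Silylation of an α-diazo ketone, in which the nucleophilic diazo carbon attacks the silyl triflate and the hindered amine removes the proton.

Step 4
Reactants: 6 (E)-1-diazo-4-methoxy-1-(triisopropylsilyl)but-3-en-2-one
Product: 7 (E)-4-methoxy-2-(triisopropylsilyl)buta-1,3-dien-1-one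
Conditions: hν (300 nm), benzene, rt
Reagents that add atoms: none
Why: Photochemical Wolff rearrangement, in which loss of nitrogen and 1,2-shift of the methoxyvinyl group to the carbene carbon give a vinylketene that the silyl group on the ketene carbon protects from dimerization so that it can be isolated.

Step 5
Reactants: 2 1,1-dibromoheptadecan-2-one; 7 (E)-4-methoxy-2-(triisopropylsilyl)buta-1,3-dien-1-one
Product: 11 6-methoxy-2-pentadecyl-3-[(triisopropylsilyl)oxy]phenol, via lithium dibromo enolate 8 (not isolated), via lithium heptadec-1-yn-1-olate 9 (not isolated), via 3-oxidodienylketene 10 (not isolated)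
Conditions: 2, LiN(SiMe3)2 (1.0 equiv), THF, −78 °C; n-BuLi (1.0 equiv), −78 °C to rt; then 7, −78 °C to 40 °C; AcOH quench
Reagents that add atoms: none
Why: LiN(SiMe3)2 removes the acidic CHBr2 proton of 2 to give dibromo enolate 8, bromine–lithium exchange with n-BuLi then triggers the carbenoid 1,2-shift of the pentadecyl group (Kowalski rearrangement) to ynolate 9 with no alkoxide in the flask, and the alkyl-bearing carbon of 9 C-acylates the ketene carbonyl of 7 anti to the bulky silyl group, so that 3-oxidodienylketene 10 forms with the new ketene and the methoxyvinyl arm on the same side of the enolate double bond. The closest known reaction type is the benzannulation of lithium ynolates with (trialkylsilyl)vinylketenes to resorcinol monosilyl ethers. The six-membered ring closes by thermal disrotatory 6π electrocyclization of the ketene C=C, enolate C=C and enol ether C=C of 10, the bond forming between the ketene carbon and the methoxy-bearing terminus. Enolization then aromatizes the ring and a 1,3 carbon-to-oxygen silyl shift moves the silyl group onto the neighbouring oxygen, so no stereocentre is formed. The step needs regiocontrol (alkyl carbon of 9 to the ketene carbonyl, oxygen-bearing carbon to the methoxy terminus), which the polarity of ynolate and ketene fixes, and Z geometry of the enolate, which the silyl group secures; the enol ether geometry only affects the rate of closure.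

Step 6
Reactants: 11 6-methoxy-2-pentadecyl-3-[(triisopropylsilyl)oxy]phenol
Product: 12 5-methoxy-3-pentadecyl-2-[(triisopropylsilyl)oxy]cyclohexa-2,5-diene-1,4-dione
Conditions: ON(SO3K)2 (2.5 equiv), KH2PO4, Bu4NHSO4 (cat.), CH2Cl2–H2O, rt
Reagents that add atoms: dipotassium nitrosodisulfonate (Fremy's salt), [K+].[K+].[O]N(S(=O)(=O)[O-])S(=O)(=O)[O-]
Why: Teuber oxidation, in which one nitrosodisulfonate radical abstracts the phenolic hydrogen and a second couples at the only free para position, after which loss of imidodisulfonate gives the para-quinone; both ortho positions are blocked.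

Step 7
Reactants: 12 5-methoxy-3-pentadecyl-2-[(triisopropylsilyl)oxy]cyclohexa-2,5-diene-1,4-dione
Product: 13 2-hydroxy-5-methoxy-3-pentadecylcyclohexa-2,5-diene-1,4-dione
Conditions: 48% aq HF, MeCN–THF, 0 °C to rt
Reagents that add atoms: none
Why: The 2-silyloxyquinone is a vinylogous silyl ester and should be cleaved by fluoride under acidic conditions that leave the 5-methoxy group (a vinylogous methyl ester) untouched.

**Compound list**

1 | ethyl hexadecanoate (ethyl palmitate) | CCCCCCCCCCCCCCCC(=O)OCC | starting material
2 | 1,1-dibromoheptadecan-2-one | CCCCCCCCCCCCCCCC(=O)C(Br)Br | intermediate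
3 | (E)-4-methoxybut-3-en-2-one | CO/C=C/C(C)=O | starting material
4 | (E)-1,1,1-trifluoro-6-methoxyhex-5-ene-2,4-dione | CO/C=C/C(=O)CC(=O)C(F)(F)F | intermediate (not isolated)
5 | (E)-1-diazo-4-methoxybut-3-en-2-one | CO/C=C/C(=O)C=[N+]=[N-] | intermediate
6 | (E)-1-diazo-4-methoxy-1-(triisopropylsilyl)but-3-en-2-one | CO/C=C/C(=O)C(=[N+]=[N-])[Si](C(C)C)(C(C)C)C(C)C | intermediate
7 | (E)-4-methoxy-2-(triisopropylsilyl)buta-1,3-dien-1-one | CO/C=C/C(=C=O)[Si](C(C)C)(C(C)C)C(C)C | intermediate
8 | lithium 1,1-dibromoheptadec-1-en-2-olate (dibromo enolate) | CCCCCCCCCCCCCCCC([O-])=C(Br)Br.[Li+] | intermediate (not isolated)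
9 | lithium heptadec-1-yn-1-olate | CCCCCCCCCCCCCCCC#C[O-].[Li+] | intermediate (not isolated)
10 | lithium (3Z,5E)-6-methoxy-1-oxo-2-pentadecyl-4-(triisopropylsilyl)hexa-1,3,5-trien-3-olate (3-oxidodienylketene) | O=C=C(CCCCCCCCCCCCCCC)/C([O-])=C(/[Si](C(C)C)(C(C)C)C(C)C)\C=C\OC.[Li+] | intermediate (not isolated)
11 | 6-methoxy-2-pentadecyl-3-[(triisopropylsilyl)oxy]phenol | CCCCCCCCCCCCCCCc1c(O)c(OC)ccc1O[Si](C(C)C)(C(C)C)C(C)C | intermediate
12 | 5-methoxy-3-pentadecyl-2-[(triisopropylsilyl)oxy]cyclohexa-2,5-diene-1,4-dione | CCCCCCCCCCCCCCCC1=C(O[Si](C(C)C)(C(C)C)C(C)C)C(=O)C=C(OC)C1=O | intermediate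
13 | 2-hydroxy-5-methoxy-3-pentadecylcyclohexa-2,5-diene-1,4-dione | CCCCCCCCCCCCCCCC1=C(O)C(=O)C=C(OC)C1=O | target

**Step count and risks**

Total: 7 steps. Longest linear sequence: 6 steps (3 to 13, steps 2–7); step 1 is a one-step side branch that feeds step 5.

Step 5 is the most likely to fail. The ynolate may C-acylate the ketene without the adduct closing, the butyl bromide and amine left from the rearrangement may intercept the ynolate or the ketene, or the electron-rich ketene 7 may oligomerize under the basic conditions. The fallback is a neutral photochemical vinylketene–alkyne benzannulation that sets out from dibromo ketone 2 and diazo ketone 5 and comes back at phenol 11; it also makes steps 3 and 4 unnecessary. Ketone 2 is rearranged as in step 5 (LiN(SiMe3)2, n-BuLi, THF, −78 °C to rt) but the solution is quenched with i-Pr3SiCl, which should give the purified siloxyalkyne triisopropyl(heptadec-1-yn-1-yloxy)silane F1. Irradiation of 5 in the presence of F1 (ClCH2CH2Cl, 300 nm, then 80 °C) should give, by Wolff rearrangement, (E)-4-methoxybuta-1,3-dien-1-one F2. The siloxyalkyne traps F2 in a [2+2] cycloaddition as 4-[(E)-2-methoxyethenyl]-2-pentadecyl-3-[(triisopropylsilyl)oxy]cyclobut-2-en-1-one F3 (racemic). Reversible 4π ring opening of F3 gives the dienylketene (3E,5E)-6-methoxy-2-pentadecyl-3-[(triisopropylsilyl)oxy]hexa-1,3,5-trien-1-one F4, and 6π closure and enolization then deliver the same phenol 11, with the silyl ether now coming from the alkyne oxygen.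

Step 2 is the next risk. The enolized trifluoroacetyl intermediate 4 may cyclize onto the methoxyvinyl terminus with loss of methanol to a 4-pyranone, or the enol ether may hydrolyse during the quench. The fallback sets out from 3 and comes back at 5 without ever forming a 1,3-diketone. Me3SiCl, Et3N and ZnCl2 should convert 3 to (E)-1-methoxy-3-(trimethylsilyloxy)buta-1,3-diene F5. N-Bromosuccinimide then brominates the terminal methylene to give (E)-1-bromo-4-methoxybut-3-en-2-one F6. N,N'-Ditosylhydrazine and DBU convert the bromomethyl ketone to diazo ketone 5 by N-alkylation and elimination of sulfinate.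

Step 6 is the third risk. Oxidative coupling of the phenoxyl radical, slow attack at the para position next to the bulky silyl ether, or sluggish reaction of the lipophilic phenol in the two-phase medium may compete with para oxygenation. The fallback sets out from 11 and comes back at 13, installing the oxygen by formylation and Dakin oxidation. Bu4NF in THF should give 4-methoxy-2-pentadecylbenzene-1,3-diol F7. Vilsmeier–Haack formylation (POCl3, DMF) at the one position that is ortho and para to the two hydroxyls gives 2,4-dihydroxy-5-methoxy-3-pentadecylbenzaldehyde F8. Dakin oxidation (H2O2, NaHCO3) exchanges the formyl group for hydroxyl to give 5-methoxy-3-pentadecylbenzene-1,2,4-triol F9, which air should oxidize in the same flask to 13.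

**Further compounds**

F1 | step 5 | triisopropyl(heptadec-1-yn-1-yloxy)silane | CCCCCCCCCCCCCCCC#CO[Si](C(C)C)(C(C)C)C(C)C
F2 | step 5 | (E)-4-methoxybuta-1,3-dien-1-one | CO/C=C/C=C=O
F3 | step 5 | 4-[(E)-2-methoxyethenyl]-2-pentadecyl-3-[(triisopropylsilyl)oxy]cyclobut-2-en-1-one (racemic) | CCCCCCCCCCCCCCCC1=C(O[Si](C(C)C)(C(C)C)C(C)C)C(/C=C/OC)C1=O
F4 | step 5 | (3E,5E)-6-methoxy-2-pentadecyl-3-[(triisopropylsilyl)oxy]hexa-1,3,5-trien-1-one | O=C=C(CCCCCCCCCCCCCCC)/C(O[Si](C(C)C)(C(C)C)C(C)C)=C\C=C\OC
F5 | step 2 | (E)-1-methoxy-3-(trimethylsilyloxy)buta-1,3-diene | CO/C=C/C(=C)O[Si](C)(C)C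
F6 | step 2 | (E)-1-bromo-4-methoxybut-3-en-2-one | CO/C=C/C(=O)CBr
F7 | step 6 | 4-methoxy-2-pentadecylbenzene-1,3-diol | CCCCCCCCCCCCCCCc1c(O)c(OC)ccc1O
F8 | step 6 | 2,4-dihydroxy-5-methoxy-3-pentadecylbenzaldehyde | CCCCCCCCCCCCCCCc1c(O)c(OC)cc(C=O)c1O
F9 | step 6 | 5-methoxy-3-pentadecylbenzene-1,2,4-triol | CCCCCCCCCCCCCCCc1c(O)c(OC)cc(O)c1O
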